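**The question.** Ask which flask ends with more target, in percent of its own charge, then turn it round: what would zeta need in order to pass gamma?

| flask | starting material | free enzyme | temperature | remark | time |
|---|---|---|---|---|---|
| teal | 0.013 M | 0.23 µM | 37 °C | run made earlier |  |
| amber | 0.013 M | 0.17 µM | 37 °C | run made earlier |  |
| gamma | 0.013 M | 0.35 µM |  | at 37 °C until 4.0 h, from then on at 7 °C | 20 h |
| zeta | 0.040 M | 0.35 µM |  | at 37 °C throughout | 20 h |

- teal (time / h: target / %): 1.00: 2.7; 3.00: 14.5; 6.00: 23.2; 8.00: 28.0; 12.0: 38.2
- amber (time / h: target / %): 1.00: 3.5; 3.00: 10.4; 6.00: 15.9; 8.00: 18.6; 12.0: 28.2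

(scatter of a reading: 1 percentage point)

- percentages count the starting material that a species holds: one side product counts as two
- target is meant together with its idle complex
- the numbers in the tables scatter by 1 percentage point (one standard deviation)
- steps thought possible: free enzyme -> unfolded enzyme; starting material + free enzyme <-> starting complex; starting complex <-> free enzyme + target; starting material + target -> side product; free enzyme + target <-> idle complex; starting complex -> spent catalyst
- the earlier runs do not show what temperature does; that part of a forecast is a guess

1. the flask that ends with the higher amount of target, in percent of the starting material charged, or "neither" when 2 percentage points or less lies between them (gamma / zeta / neither)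
2. final target, as a percentage of the starting material charged, in gamma
3. final target, as a percentage of the starting material charged, in zeta

**Two readings.** From the 3.00 h readings of both runs, take the enzyme's pace, its turnover: 2700 h⁻¹. Teal's later slope lies beneath that pace, so take the gap as target lost to side product and, dividing by the full charge although starting material falls over those hours, get a rough loss constant of 6.24 L mol⁻¹ h⁻¹.

**The ceiling.** Set making equal to losing, and call the target level where they balance the ceiling: making over the loss constant times the starting material present. At zeta's full charge it stands at 9.45%, and it grows as the fraction left shrinks.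

**The opposite outcome.** Approaching its own ceiling, gamma holds about 24.8% at 4.0 h; count nothing for the cold, which is a guess. Zeta's ceiling starts lower, and reaches that level only with 38.1% of its charge left. Even with loss as fast as making, that takes 13.1 h, and target then trails by about 10.5 h, longer than the 6.90 h remaining. So expect gamma ahead.

**The result.** The forecast gave 29% for gamma, 31% for zeta and neither, in its words: “The two are too close to separate.” The flasks give 27.5% in gamma and 17.7% in zeta, so gamma ends higher.

    free enzyme → unfolded enzyme (k = 3.30 × 10⁻⁴ h⁻¹, Ea = 282 kJ mol⁻¹)
    starting material + free enzyme ⇌ starting complex (K = 3300 L mol⁻¹, k = 3.00 × 10⁶ L mol⁻¹ h⁻¹, Ea = 45.0 kJ mol⁻¹, ΔH = 10.0 kJ mol⁻¹)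
    starting complex ⇌ free enzyme + target (K = 0.0310 M, k = 2700 h⁻¹, Ea = 71.0 kJ mol⁻¹, ΔH = −15.0 kJ mol⁻¹)
    starting material + target → side product (k = 5.00 L mol⁻¹ h⁻¹, Ea = 72.0 kJ mol⁻¹)
    free enzyme + target ⇌ idle complex (K = 25.0 L mol⁻¹, k = 680 L mol⁻¹ h⁻¹, Ea = 62.0 kJ mol⁻¹, ΔH = −56.0 kJ mol⁻¹)
    starting complex → spent catalyst (k = 0.00500 h⁻¹, Ea = 109 kJ mol⁻¹)
    (constants at 37 °C)

**Not at rest.** Zeta at 20 h has 33% of its charge left, which lifts its ceiling to 28.6%, with target still beneath it. At 200 h zeta reaches 26.4% with 0.224% starting material left, while gamma reaches 62.9% with 12.2% left.

**A neighbour.** For a neighbour of gamma, alike but for 0.033 M of starting material charged, the ceiling is 13.9%, and 4.0 h of approach gives 7.80%. It ends at 9.43%, under that ceiling, with 83% left.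

The numbers in the tables are simulated from invented constants, noise included.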